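## Retrosynthetic overview

1. The C5 isobutyryl group goes on last, by acylation of the bridgehead anion of the cage triketone.
2. The cage closes through the C4–C5 bond (intramolecular Mukaiyama aldol, then oxidation); before that, C1 is geranylated and the C1–C2 bond is made by intramolecular C-acylation of a cyclohexanone enolate.
3. The cyclopentane comes from intramolecular malonate alkylation (C3–C14); the two malonate esters are told apart by selective saponification, which fixes C3.
4. Key fragment union: an intermolecular copper–bis(oxazoline) Mukaiyama–Michael addition of a thioisobutyrate silyl ketene acetal to an alkylidene malonate (C11–C12 bond, sets C11); the acceptor comes from a Knoevenagel condensation.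
5. Ring order: cyclohexanone (from 4,4-dimethylcyclohexenone by CBS reduction, Johnson–Claisen to set C7, allylic oxidation) → cyclopentane → first seven-membered ring (C1–C2) → trione six-membered ring and second seven-membered ring together (C4–C5).

Assumption: the (S,S)-configured ligand in step 10 gives the 2S adduct 16 as drawn; if the sense of induction is the opposite, the (R,R)-ligand is used.

Locants used in the names of polycycles: C1 (geranyl-bearing carbon), C2/C4/C9 (carbonyl carbons), C3 (ring-fusion carbon), C5 (isobutyryl-bearing carbon), C6 (CMe2), C7 (CH), C8 (CH2), C10 (CH2 on C7), C11 (CH joining C10, C3, C12), C12 (CMe2), C13 and C14 (CH2; C14 on C3). In these locants the target is 1R,3S,5S,7R,11R.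

## Route

Step 1
Reactants: 1 4,4-dimethylcyclohex-2-en-1-one
Product: 2 (1R)-4,4-dimethylcyclohex-2-en-1-ol
Conditions: (S)-2-methyl-CBS-oxazaborolidine (10 mol%), BH3·SMe2, THF, −20 °C; MeOH, aq work-up
Reagents that add atoms: none
Why: Corey–Bakshi–Shibata 1,2-reduction in which the (S)-oxazaborolidine treats the alkenyl arm as the large group and gives the (R)-allylic alcohol.

Step 2
Reactants: 2 (1R)-4,4-dimethylcyclohex-2-en-1-ol; 3 triethyl orthoacetate
Product: 5 ethyl 2-[(1R)-6,6-dimethylcyclohex-2-en-1-yl]acetate, via mixed ketene acetal 4 (not isolated)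
Conditions: EtCO2H (5 mol%), 3 (6 equiv, neat), 140 °C, EtOH distilled off
Reagents that add atoms: none
Why: Johnson–Claisen rearrangement; the suprafacial chair [3,3] shift transfers the carbinol chirality to the new C7–C10 bond on the same ring face, setting C7 next to the gem-dimethyl carbon.

Step 3
Reactants: 5 ethyl 2-[(1R)-6,6-dimethylcyclohex-2-en-1-yl]acetate
Product: 6 ethyl 2-[(1R)-6,6-dimethyl-4-oxocyclohex-2-en-1-yl]acetate
Conditions: Pd(OH)2/C (5 mol%), t-BuOOH (5 equiv), K2CO3 (0.25 equiv), CH2Cl2, 4 °C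
Reagents that add atoms: tert-butyl hydroperoxide CC(C)(C)OO
Why: Corey–Yu allylic oxidation converts the only allylic CH2 into the enone carbonyl (future C9), the other allylic position being the shielded C7 methine.

Step 4
Reactants: 6 ethyl 2-[(1R)-6,6-dimethyl-4-oxocyclohex-2-en-1-yl]acetate
Product: 7 ethyl 2-[(1S)-2,2-dimethyl-4-oxocyclohexyl]acetate
Conditions: H2 (1 atm), Pd/C, EtOAc, rt
Reagents that add atoms: none
Why: Heterogeneous catalytic hydrogenation saturates the enone C=C without touching C7 (the descriptor changes from R to S only through CIP priorities).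

Step 5
Reactants: 7 ethyl 2-[(1S)-2,2-dimethyl-4-oxocyclohexyl]acetate
Product: 8 ethyl 2-[(8S)-7,7-dimethyl-1,4-dioxaspiro[4.5]decan-8-yl]acetate
Conditions: HOCH2CH2OH, p-TsOH (cat.), benzene, reflux, Dean–Stark
Reagents that add atoms: ethane-1,2-diol OCCO
Why: Acid-catalysed ketalisation masks the ketone as a dioxolane for the hydride, ylide and borane steps that follow.

Step 6
Reactants: 8 ethyl 2-[(8S)-7,7-dimethyl-1,4-dioxaspiro[4.5]decan-8-yl]acetate
Product: 9 2-[(8S)-7,7-dimethyl-1,4-dioxaspiro[4.5]decan-8-yl]acetaldehyde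
Conditions: i-Bu2AlH (1.1 equiv), CH2Cl2, −78 °C; aq work-up
Reagents that add atoms: none
Why: DIBAL partial reduction stops at the aldehyde because the tetrahedral aluminium hemiacetal is stable at −78 °C.

Step 7
Reactants: 9 2-[(8S)-7,7-dimethyl-1,4-dioxaspiro[4.5]decan-8-yl]acetaldehyde; 10 dimethyl malonate
Product: 11 dimethyl 2-{2-[(8S)-7,7-dimethyl-1,4-dioxaspiro[4.5]decan-8-yl]ethylidene}propanedioate
Conditions: piperidine (10 mol%), AcOH (10 mol%), benzene, reflux, Dean–Stark
Reagents that add atoms: none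
Why: Knoevenagel condensation (aldol-type) driven by water removal gives the chelating alkylidene malonate acceptor, which has no alkene geometry issue.

Step 8
Reactants: 12 2-methylpropanoyl chloride; 13 ethanethiol
Product: 14 S-ethyl 2-methylpropanethioate
Conditions: Et3N, CH2Cl2, 0 °C
Reagents that add atoms: none
Why: Simple acyl substitution of the acid chloride by the thiol.

Step 9
Reactants: 14 S-ethyl 2-methylpropanethioate
Product: 15 {[1-(ethylsulfanyl)-2-methylprop-1-en-1-yl]oxy}trimethylsilane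
Conditions: LiN(i-Pr)2, THF, −78 °C; then Me3SiCl
Reagents that add atoms: chlorotrimethylsilane C[Si](C)(C)Cl
Why: O-silylation of the thioester enolate gives the silyl ketene thioacetal, which has no geometric isomers because the two methyl groups are identical.

Step 10
Reactants: 11 dimethyl 2-{2-[(8S)-7,7-dimethyl-1,4-dioxaspiro[4.5]decan-8-yl]ethylidene}propanedioate; 15 {[1-(ethylsulfanyl)-2-methylprop-1-en-1-yl]oxy}trimethylsilane
Product: 16 dimethyl 2-[(2S)-1-[(8S)-7,7-dimethyl-1,4-dioxaspiro[4.5]decan-8-yl]-4-(ethylsulfanyl)-3,3-dimethyl-4-oxobutan-2-yl]propanedioate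
Conditions: [Cu((S,S)-t-Bu-box)](SbF6)2 (10 mol%), (CF3)2CHOH (2 equiv), PhMe/CH2Cl2 3:1, −78 → −20 °C
Reagents that add atoms: none
Why: Intermolecular Evans-type Mukaiyama–Michael addition in which the copper-chelated alkylidene malonate is attacked on one face under catalyst control, setting C11 and the adjacent quaternary C12 while the remote C7 centre has little influence.

Step 11
Reactants: 16 thioester malonate (as named in step 10)
Product: 17 dimethyl 2-[(2S)-1-[(8S)-7,7-dimethyl-1,4-dioxaspiro[4.5]decan-8-yl]-3,3-dimethyl-4-oxobutan-2-yl]propanedioate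
Conditions: Et3SiH (3 equiv), Pd/C (10 mol%), acetone, rt
Reagents that add atoms: none
Why: Fukuyama reduction converts only the thioester into the aldehyde and leaves the methyl esters and the dioxolane alone.

Step 12
Reactants: 17 aldehyde malonate (as named in step 11)
Product: 18 dimethyl 2-[(2S)-1-[(8S)-7,7-dimethyl-1,4-dioxaspiro[4.5]decan-8-yl]-3,3-dimethylpent-4-en-2-yl]propanedioate
Conditions: Ph3PCH3Br (2.6 equiv), KOt-Bu (2.5 equiv), THF, 0 °C → rt
Reagents that add atoms: methyltriphenylphosphonium bromide C[P+](c1ccccc1)(c1ccccc1)c1ccccc1.[Br-]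
Why: Wittig methylenation of the non-enolisable neopentyl aldehyde, with excess ylide to cover the acidic malonate C–H.

Step 13
Reactants: 18 vinyl malonate (as named in step 12)
Product: 20 dimethyl 2-[(2S)-1-[(8S)-7,7-dimethyl-1,4-dioxaspiro[4.5]decan-8-yl]-5-hydroxy-3,3-dimethylpentan-2-yl]propanedioate, via alkylborane 19 (not isolated)
Conditions: 9-BBN (1.5 equiv), THF, 0 °C → rt; then H2O2, aq NaOAc, 0 °C
Reagents that add atoms: hydrogen peroxide OO
Why: Anti-Markovnikov hydroboration–oxidation of the terminal alkene delivers the primary alcohol (future C14).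

Step 14
Reactants: 20 hydroxy malonate (as named in step 13)
Product: 21 dimethyl 2-[(2S)-1-[(8S)-7,7-dimethyl-1,4-dioxaspiro[4.5]decan-8-yl]-5-iodo-3,3-dimethylpentan-2-yl]propanedioate
Conditions: I2, PPh3, imidazole, CH2Cl2, 0 °C → rt
Reagents that add atoms: iodine II
Why: Appel-type (Garegg–Samuelsson) iodination of the unhindered primary alcohol under buffered conditions that spare the ketal.

Step 15
Reactants: 21 iodo malonate (as named in step 14)
Product: 22 dimethyl (2R)-2-{[(8S)-7,7-dimethyl-1,4-dioxaspiro[4.5]decan-8-yl]methyl}-3,3-dimethylcyclopentane-1,1-dicarboxylate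
Conditions: NaH (1.1 equiv), THF, 0 °C → rt
Reagents that add atoms: none
Why: Intramolecular malonate alkylation (5-exo-tet, helped by the gem-dimethyl group) closes the cyclopentane without touching C11.

Step 16
Reactants: 22 cyclopentane diester (as named in step 15)
Product: 23 (1S,2R)-2-{[(8S)-7,7-dimethyl-1,4-dioxaspiro[4.5]decan-8-yl]methyl}-1-(methoxycarbonyl)-3,3-dimethylcyclopentane-1-carboxylic acid
Conditions: KOH (1.1 equiv), MeOH/H2O 9:1, rt; AcOH to pH 5
Reagents that add atoms: potassium hydroxide [K+].[OH-]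
Why: Saponification attacks the less hindered ester, trans to the bulky C2 side chain, which fixes the C3 configuration (CO2H trans, CO2Me cis to the side chain).

Step 17
Reactants: 23 acid ester (as named in step 16)
Product: 26 (1R,2R)-2-{[(1S)-2,2-dimethyl-4-oxocyclohexyl]methyl}-1-(hydroxymethyl)-3,3-dimethylcyclopentane-1-carboxylic acid, via sodium carboxylate 24 (not isolated), via ketal hydroxy acid 25 (not isolated)
Conditions: NaH (1.0 equiv), THF, 0 °C; LiBH4 (3 equiv), MeOH (2 equiv), THF, 45 °C; then 2 M HCl, THF, rt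
Reagents that add atoms: water O
Why: LiBH4 reduces the ester but not the pre-formed carboxylate salt (no free borane is generated), and the acidic work-up hydrolyses the dioxolane.

Step 18
Reactants: 26 keto hydroxy acid (as named in step 17)
Product: 28 (1R,2R)-1-({[tert-butyl(dimethyl)silyl]oxy}methyl)-2-{[(1S)-2,2-dimethyl-4-oxocyclohexyl]methyl}-3,3-dimethylcyclopentane-1-carboxylic acid, via bis-silyl derivative 27 (not isolated)
Conditions: t-BuMe2SiCl (2.2 equiv), imidazole (4 equiv), DMF, rt; then AcOH/THF/H2O 3:1:1, rt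
Reagents that add atoms: tert-butyl(chloro)dimethylsilane CC(C)(C)[Si](C)(C)Cl
Why: Silylation protects the future C4 carbinol, and the labile silyl ester is hydrolysed selectively to return the free acid.

Step 19
Reactants: 28 silyl ether keto acid (as named in step 18)
Product: 30 C1-H tricyclic 2,9-diketone TBS ether (C1–C2 bond closed; C4 as CH2OTBS; C5 still CH2), via acyl imidazolide 29 (not isolated)
Conditions: 1,1'-carbonyldiimidazole (1.05 equiv), THF, 40 °C; then LiN(SiMe3)2 (3 equiv), THF, −78 → 0 °C; aq NH4Cl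
Reagents that add atoms: none
Why: Intramolecular Claisen-type C-acylation of the kinetic enolate at the less hindered α-CH2 (C1) by the imidazolide closes the first seven-membered ring; the enolisable β-diketone product drives it and the bridge dictates the C1 configuration.

Step 20
Reactants: 30 C1-H tricyclic 2,9-diketone TBS ether; 31 geranyl bromide
Product: 32 1-geranyl tricyclic 2,9-diketone TBS ether
Conditions: NaH (1.1 equiv), THF/DMF 4:1, 0 °C; then 31 (1.2 equiv), 0 °C → rt
Reagents that add atoms: none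
Why: C-alkylation of the β-diketone enolate, whose bridgehead position disfavours O-alkylation and leaves only the exo face open, creates the C1 quaternary centre with the geranyl group equatorial.

Step 21
Reactants: 32 1-geranyl tricyclic 2,9-diketone TBS ether
Product: 33 1-geranyl tricyclic 2,9-diketone C4 primary alcohol
Conditions: HF·pyridine, pyridine, THF, 0 °C → rt
Reagents that add atoms: none
Why: Fluoride desilylation under buffered, non-basic conditions avoids retro-aldol loss of the hydroxymethyl group.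

Step 22
Reactants: 33 1-geranyl tricyclic 2,9-diketone C4 primary alcohol
Product: 34 1-geranyl tricyclic 2,9-diketone C4 aldehyde
Conditions: Dess–Martin periodinane, CH2Cl2, rt
Reagents that add atoms: none
Why: Dess–Martin oxidation gives the non-enolisable neopentyl aldehyde without affecting the trisubstituted alkenes.

Step 23
Reactants: 34 1-geranyl tricyclic 2,9-diketone C4 aldehyde
Product: 37 cage aldol (4-hydroxy-2,9-dione with C5-H; C4 epimers), via silyl enol ether 35 (not isolated), via silyl aldol 36 (not isolated)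
Conditions: Me3SiOTf (2.5 equiv), i-Pr2NEt (3 equiv), CH2Cl2, −78 → 0 °C; then 1 M HCl, THF, 0 °C
Reagents that add atoms: none
Why: Soft enolisation gives the only possible silyl enol ether (C9/C5), which adds axially to the activated aldehyde in an intramolecular Mukaiyama aldol that closes the trione ring and the second seven-membered ring; the cage fixes C5 and the C4 epimers converge in step 24.

Step 24
Reactants: 37 cage aldol
Product: 38 cage 2,4,9-triketone with C5-H
Conditions: Dess–Martin periodinane, CH2Cl2, rt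
Reagents that add atoms: none
Why: Dess–Martin oxidation of the secondary carbinol removes the C4 stereocentre and gives the non-enolisable trione.

Step 25
Reactants: 38 cage 2,4,9-triketone with C5-H; 12 2-methylpropanoyl chloride
Product: 39 target CNP0313870.1
Conditions: LiTMP (1.3 equiv, from 2,2,6,6-tetramethylpiperidine and n-BuLi), THF, −78 °C; then 12 (1.5 equiv), −78 → −40 °C
Reagents that add atoms: none
Why: Bridgehead deprotonation of the only acidic C–H (C5, between two ketones) gives a σ-carbanion that cannot O-acylate and is C-acylated with retention, as in bridgehead acylations of bicyclo[3.3.1]nonane triones.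

## Compound list

1 | 4,4-dimethylcyclohex-2-en-1-one | CC1(C)CCC(=O)C=C1 | starting material
2 | (1R)-4,4-dimethylcyclohex-2-en-1-ol | O[C@H]1C=CC(C)(C)CC1 | intermediate
3 | triethyl orthoacetate | CCOC(C)(OCC)OCC | starting material
4 | mixed ketene acetal, (1R)-1-[(1-ethoxyethenyl)oxy]-4,4-dimethylcyclohex-2-ene | C=C(OCC)O[C@H]1C=CC(C)(C)CC1 | intermediate
5 | ethyl 2-[(1R)-6,6-dimethylcyclohex-2-en-1-yl]acetate | CCOC(=O)C[C@@H]1C=CCCC1(C)C | intermediate
6 | ethyl 2-[(1R)-6,6-dimethyl-4-oxocyclohex-2-en-1-yl]acetate | CCOC(=O)C[C@@H]1C=CC(=O)CC1(C)C | intermediate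
7 | ethyl 2-[(1S)-2,2-dimethyl-4-oxocyclohexyl]acetate | CCOC(=O)C[C@@H]1CCC(=O)CC1(C)C | intermediate
8 | ethyl 2-[(8S)-7,7-dimethyl-1,4-dioxaspiro[4.5]decan-8-yl]acetate | CCOC(=O)C[C@@H]1CCC2(OCCO2)CC1(C)C | intermediate
9 | 2-[(8S)-7,7-dimethyl-1,4-dioxaspiro[4.5]decan-8-yl]acetaldehyde | O=CC[C@@H]1CCC2(OCCO2)CC1(C)C | intermediate
10 | dimethyl malonate | COC(=O)CC(=O)OC | starting material
11 | dimethyl 2-{2-[(8S)-7,7-dimethyl-1,4-dioxaspiro[4.5]decan-8-yl]ethylidene}propanedioate | COC(=O)C(=CC[C@@H]1CCC2(OCCO2)CC1(C)C)C(=O)OC | intermediate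
12 | 2-methylpropanoyl chloride (isobutyryl chloride) | CC(C)C(=O)Cl | starting material
13 | ethanethiol | CCS | starting material
14 | S-ethyl 2-methylpropanethioate | CCSC(=O)C(C)C | intermediate
15 | {[1-(ethylsulfanyl)-2-methylprop-1-en-1-yl]oxy}trimethylsilane | CCSC(O[Si](C)(C)C)=C(C)C | intermediate
16 | dimethyl 2-[(2S)-1-[(8S)-7,7-dimethyl-1,4-dioxaspiro[4.5]decan-8-yl]-4-(ethylsulfanyl)-3,3-dimethyl-4-oxobutan-2-yl]propanedioate | CCSC(=O)C(C)(C)[C@@H](C[C@@H]1CCC2(OCCO2)CC1(C)C)C(C(=O)OC)C(=O)OC | intermediate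
17 | dimethyl 2-[(2S)-1-[(8S)-7,7-dimethyl-1,4-dioxaspiro[4.5]decan-8-yl]-3,3-dimethyl-4-oxobutan-2-yl]propanedioate | O=CC(C)(C)[C@@H](C[C@@H]1CCC2(OCCO2)CC1(C)C)C(C(=O)OC)C(=O)OC | intermediate
18 | dimethyl 2-[(2S)-1-[(8S)-7,7-dimethyl-1,4-dioxaspiro[4.5]decan-8-yl]-3,3-dimethylpent-4-en-2-yl]propanedioate | C=CC(C)(C)[C@@H](C[C@@H]1CCC2(OCCO2)CC1(C)C)C(C(=O)OC)C(=O)OC | intermediate
19 | B-alkyl-9-borabicyclo[3.3.1]nonane from 18 (boron on the terminal carbon) | C1CCC2CCCC1B2CCC(C)(C)[C@@H](C[C@@H]1CCC2(OCCO2)CC1(C)C)C(C(=O)OC)C(=O)OC | intermediate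
20 | dimethyl 2-[(2S)-1-[(8S)-7,7-dimethyl-1,4-dioxaspiro[4.5]decan-8-yl]-5-hydroxy-3,3-dimethylpentan-2-yl]propanedioate | OCCC(C)(C)[C@@H](C[C@@H]1CCC2(OCCO2)CC1(C)C)C(C(=O)OC)C(=O)OC | intermediate
21 | dimethyl 2-[(2S)-1-[(8S)-7,7-dimethyl-1,4-dioxaspiro[4.5]decan-8-yl]-5-iodo-3,3-dimethylpentan-2-yl]propanedioate | ICCC(C)(C)[C@@H](C[C@@H]1CCC2(OCCO2)CC1(C)C)C(C(=O)OC)C(=O)OC | intermediate
22 | dimethyl (2R)-2-{[(8S)-7,7-dimethyl-1,4-dioxaspiro[4.5]decan-8-yl]methyl}-3,3-dimethylcyclopentane-1,1-dicarboxylate | COC(=O)C1(C(=O)OC)CCC(C)(C)[C@H]1C[C@@H]1CCC2(OCCO2)CC1(C)C | intermediate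
23 | (1S,2R)-2-{[(8S)-7,7-dimethyl-1,4-dioxaspiro[4.5]decan-8-yl]methyl}-1-(methoxycarbonyl)-3,3-dimethylcyclopentane-1-carboxylic acid (CO2H trans to the C2 side chain) | OC(=O)[C@]1(C(=O)OC)CCC(C)(C)[C@H]1C[C@@H]1CCC2(OCCO2)CC1(C)C | intermediate
24 | sodium salt of 23 | [Na+].[O-]C(=O)[C@]1(C(=O)OC)CCC(C)(C)[C@H]1C[C@@H]1CCC2(OCCO2)CC1(C)C | intermediate
25 | (1R,2R)-2-{[(8S)-7,7-dimethyl-1,4-dioxaspiro[4.5]decan-8-yl]methyl}-1-(hydroxymethyl)-3,3-dimethylcyclopentane-1-carboxylic acid (CH2OH cis to the C2 side chain) | OC(=O)[C@]1(CO)CCC(C)(C)[C@H]1C[C@@H]1CCC2(OCCO2)CC1(C)C | intermediate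
26 | (1R,2R)-2-{[(1S)-2,2-dimethyl-4-oxocyclohexyl]methyl}-1-(hydroxymethyl)-3,3-dimethylcyclopentane-1-carboxylic acid | OC(=O)[C@]1(CO)CCC(C)(C)[C@H]1C[C@@H]1CCC(=O)CC1(C)C | intermediate
27 | bis-silyl derivative of 26 (TBS ether and TBS ester) | CC(C)(C)[Si](C)(C)OC(=O)[C@]1(CO[Si](C)(C)C(C)(C)C)CCC(C)(C)[C@H]1C[C@@H]1CCC(=O)CC1(C)C | intermediate
28 | (1R,2R)-1-({[tert-butyl(dimethyl)silyl]oxy}methyl)-2-{[(1S)-2,2-dimethyl-4-oxocyclohexyl]methyl}-3,3-dimethylcyclopentane-1-carboxylic acid | OC(=O)[C@]1(CO[Si](C)(C)C(C)(C)C)CCC(C)(C)[C@H]1C[C@@H]1CCC(=O)CC1(C)C | intermediate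
29 | acyl imidazolide of 28 | O=C(n1ccnc1)[C@]1(CO[Si](C)(C)C(C)(C)C)CCC(C)(C)[C@H]1C[C@@H]1CCC(=O)CC1(C)C | intermediate
30 | C1-H tricyclic 2,9-diketone: the C9 cyclohexanone (C1-H, C8, C7, C6 gem-dimethyl, C5 H2) bridged C1–C2(=O)–C3–C11–C10–C7; C3 bears CH2OTBS (C4) and is fused to the 12,12-dimethylcyclopentane (C3, C11–C14); configuration as in the SMILES | O=C1CC(C)(C)[C@H]2C[C@@H]1C(=O)[C@]1(CO[Si](C)(C)C(C)(C)C)CCC(C)(C)[C@H]1C2 | intermediate
31 | geranyl bromide, (2E)-1-bromo-3,7-dimethylocta-2,6-diene | CC(C)=CCC/C(C)=C/CBr | starting material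
32 | 1-geranyl derivative of 30 (geranyl on C1, exo) | CC(C)=CCC/C(C)=C/C[C@@]1(C(=O)CC3(C)C)C[C@H]3C[C@@H]4C(C)(C)CC[C@@]4(CO[Si](C)(C)C(C)(C)C)C1=O | intermediate
33 | C4 primary alcohol from 32 | CC(C)=CCC/C(C)=C/C[C@@]1(C(=O)CC3(C)C)C[C@H]3C[C@@H]4C(C)(C)CC[C@@]4(CO)C1=O | intermediate
34 | C4 aldehyde (formyl group on C3, cis to C10) | CC(C)=CCC/C(C)=C/C[C@@]1(C(=O)CC3(C)C)C[C@H]3C[C@@H]4C(C)(C)CC[C@@]4(C=O)C1=O | intermediate
35 | C9 trimethylsilyl enol ether (C5=C9) of 34 | CC(C)=CCC/C(C)=C/C[C@@]1(C(O[Si](C)(C)C)=CC3(C)C)C[C@H]3C[C@@H]4C(C)(C)CC[C@@]4(C=O)C1=O | intermediate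
36 | O-trimethylsilyl cage aldol (C4–C5 bond closed; C4 epimers) | CC(C)=CCC/C(C)=C/C[C@@]12C[C@H]3C[C@@H]4C(C)(C)CC[C@]4(C1=O)C(O[Si](C)(C)C)[C@@H](C2=O)C3(C)C | intermediate
37 | cage aldol, 4-hydroxy-2,9-dione with C5-H (C4 epimers) | CC(C)=CCC/C(C)=C/C[C@@]12C[C@H]3C[C@@H]4C(C)(C)CC[C@]4(C1=O)C(O)[C@@H](C2=O)C3(C)C | intermediate
38 | cage 2,4,9-triketone with C5-H (target lacking the isobutyryl group) | CC(C)=CCC/C(C)=C/C[C@@]12C[C@H]3C[C@@H]4C(C)(C)CC[C@]4(C1=O)C(=O)[C@@H](C2=O)C3(C)C | intermediate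
39 | CNP0313870.1 (1R,3S,5S,7R,11R in the locants used here) | CC(C)=CCC/C(C)=C/C[C@@]12C[C@H]3C[C@@H]4C(C)(C)CC[C@]4(C1=O)C(=O)[C@@](C(=O)C(C)C)(C2=O)C3(C)C | target

## Step count and weak points

Total step count: 25. Longest linear sequence: 23 steps (1 → 39 through steps 1–7 and 10–25); steps 8 and 9 prepare fragment 15.

Most likely to fail:

Step 10 (Mukaiyama–Michael). A tetrasubstituted silyl ketene thioacetal adding to an alkylidene malonate with only a primary alkyl β-substituent may be slow or poorly selective. The fallback sets out from 11 and comes back at 18. Prenylmagnesium chloride (THF, −78 °C) adds to 11 in conjugate fashion through its γ-carbon, which installs the 1,1-dimethylallyl group directly and bypasses 16 and 17. It gives 18 together with its C11 epimer; because C7 is already fixed these are diastereomers and are separated by chromatography. This fallback makes no new compound (F0).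

Step 23 (cage-closing aldol). The C5 enol ether has to reach a neopentyl aldehyde, and retro-aldol or competing silylation may win. The fallback sets out from 34 and comes back at 38. Pinnick oxidation (NaClO2, NaH2PO4, 2-methylbut-2-ene, t-BuOH/H2O) gives the keto acid F1. 1,1'-Carbonyldiimidazole converts it into the acyl imidazolide F2, and LiN(SiMe3)2 (THF, −78 → 0 °C) then forms the C4–C5 bond by kinetic C-acylation of the C5 enolate. Imidazolide is a poor nucleophile, so retro-Claisen cleavage is not an issue, and 38 is reached without passing through 37.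

Step 25 (bridgehead acylation). Deprotonation of C5-H in the rigid cage may be slow, and the acid chloride may react with residual amide base. The fallback sets out from 38 and comes back at 39. The bridgehead lithium species is trapped with the smaller and more electrophilic isobutyraldehyde to give the bridgehead carbinol F3 (carbinol epimers), and Dess–Martin oxidation of F3 gives 39.

Further compounds
F0 | step 10 | none | none
F1 | step 23 | C4 carboxylic acid from 34 (CO2H on C3 in place of CHO) | CC(C)=CCC/C(C)=C/C[C@@]1(C(=O)CC3(C)C)C[C@H]3C[C@@H]4C(C)(C)CC[C@@]4(C(=O)O)C1=O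
F2 | step 23 | acyl imidazolide of F1 | CC(C)=CCC/C(C)=C/C[C@@]1(C(=O)CC3(C)C)C[C@H]3C[C@@H]4C(C)(C)CC[C@@]4(C(=O)n5ccnc5)C1=O
F3 | step 25 | bridgehead carbinol, 5-(1-hydroxy-2-methylpropyl) cage 2,4,9-triketone (carbinol epimers) | CC(C)=CCC/C(C)=C/C[C@@]12C[C@H]3C[C@@H]4C(C)(C)CC[C@]4(C1=O)C(=O)[C@@](C(O)C(C)C)(C2=O)C3(C)C
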